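**Plan**

- Germacranolide numbering is used. The C1 ketone and the exocyclic C10=C14 methylene of the ten-membered ring (C1–C10) are an oxidised 2-methylene allylic carbinol, so the ring is cut at C1–C10 into a C1 aldehyde and a terminal C10≡C14 alkyne.
- Further cuts: the C8 tiglate and C13 acetate C–O bonds, the lactone O–C6 bond, C6–C7 (alkenylchromium plus epoxy aldehyde), C7–C11 (Claisen) and C9–C10 (acetylide plus glycidate).
- Forward: the C7–C14 piece is built from methyl (S)-glycidate and the C1–C6 piece from geraniol; they are joined at C6–C7. The butenolide closes first (step 9), the ten-membered ring last (step 14), followed by desilylation and oxidation.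
- Stereochemistry: C8 comes from the glycidate and C4/C5 from a Sharpless epoxidation. C6 is set 6R by Felkin–Anh addition and then inverted to 6S by SN2 lactonisation. C1 is transient.

Key step: step 14

Remark: C1 of 24 and 25 is written without a descriptor because both epimers give the same ketone in step 16.
Remark: the descriptor at the epoxide CH changes from R in 2 to S in 3 only because the formyl group outranks the neighbouring epoxide carbon; the spatial arrangement is unchanged.

**Route**

Step 1
Reactants: 1 geraniol
Product: 2 (2R,3R)-2,3-epoxygeraniol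
Conditions: Ti(OiPr)4 (5 mol %), D-(−)-diethyl tartrate (6 mol %), t-BuOOH, 4 Å MS, CH2Cl2, −20 °C
Reagents that add atoms: tert-butyl hydroperoxide, CC(C)(C)OO
Why: Sharpless asymmetric epoxidation acts only on the allylic 2,3-olefin, and the titanium complex of the D-(−)-tartrate delivers oxygen to the face that gives the (2R,3R)-epoxide, which becomes C5 and C4 of the target.

Step 2
Reactants: 2 (2R,3R)-2,3-epoxygeraniol
Product: 3 (2S,3R)-2,3-epoxy-3,7-dimethyloct-6-enal
Conditions: Dess–Martin periodinane, NaHCO3, CH2Cl2, 0 °C → rt
Reagents that add atoms: none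
Why: Dess–Martin oxidation of a primary 2,3-epoxy alcohol under bicarbonate buffering should stop at the aldehyde without opening the epoxide or epimerising the α-carbon.

Step 3
Reactants: 4 methyl (S)-glycidate; 5 (trimethylsilyl)acetylene
Product: 7 methyl (S)-2-hydroxypent-4-ynoate, via silylalkyne hydroxy ester 6 (not isolated)
Conditions: 5, n-BuLi, THF, −78 °C; BF3·OEt2, then 4, −78 °C; then MeOH, K2CO3, 0 °C → rt
Reagents that add atoms: none
Why: BF3-promoted alkynylation of a terminal epoxide takes place at the unsubstituted carbon remote from the ester, so the glycidate stereocentre (the future C8) is carried over untouched and C9–C10 is formed, and methanolysis of the C–Si bond in the same flask frees the terminal alkyne.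

Step 4
Reactants: 7 methyl (S)-2-hydroxypent-4-ynoate
Product: 8 methyl (S)-2-(triethylsilyloxy)pent-4-ynoate
Conditions: Et3SiCl, imidazole, CH2Cl2, 0 °C
Reagents that add atoms: chlorotriethylsilane, CC[Si](Cl)(CC)CC
Why: Standard silylation of a secondary α-hydroxy ester masks the C8 oxygen for the enolate, triflation and chromium steps.

Step 5
Reactants: 9 tert-butyl 3-hydroxypropanoate
Product: 10 tert-butyl 3-(tert-butyldimethylsilyloxy)propanoate
Conditions: t-BuMe2SiCl, imidazole, CH2Cl2, rt
Reagents that add atoms: tert-butylchlorodimethylsilane, CC(C)(C)[Si](C)(C)Cl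
Why: Standard silylation of a primary alcohol gives the C11–C13 building block, whose silyloxy group is a poor leaving group from the derived ester enolate.

Step 6
Reactants: 8 methyl (S)-2-(triethylsilyloxy)pent-4-ynoate; 10 tert-butyl 3-(tert-butyldimethylsilyloxy)propanoate
Product: 11 tert-butyl (4S)-2-[(tert-butyldimethylsilyloxy)methyl]-3-oxo-4-(triethylsilyloxy)hept-6-ynoate (C11 epimers)
Conditions: LiN(iPr)2 (from iPr2NH, n-BuLi), 10 (3.3 equiv), THF, −78 °C; then 8, −78 → −40 °C; aq. NH4Cl
Reagents that add atoms: none
Why: In this crossed Claisen condensation the lithium enolate of the tert-butyl ester, used in excess to allow for the alkyne and product protons, should acylate on the activated α-silyloxy methyl ester at low temperature and form C7–C11, the product being held as its enolate so that C8 is not epimerised.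

Step 7
Reactants: 11 β-keto ester
Product: 13 tert-butyl (2Z,4S)-2-[(tert-butyldimethylsilyloxy)methyl]-4-(triethylsilyloxy)-3-(trifluoromethylsulfonyloxy)hept-2-en-6-ynoate, via sodium enolate 12 (not isolated)
Conditions: NaH, Et2O, 0 °C; then Tf2O, −78 → 0 °C
Reagents that add atoms: trifluoromethanesulfonic anhydride, O=S(=O)(OS(=O)(=O)C(F)(F)F)C(F)(F)F
Why: O-triflation of the sodium-chelated enolate of a β-keto ester, in which the enolate oxygen and the ester carbonyl are held cis, should give the Z enol triflate with the triflate cis to the tert-butyl ester, and only the doubly activated C11–H is removed, so C8 is untouched.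

Step 8
Reactants: 13 Z enol triflate; 3 (2S,3R)-2,3-epoxy-3,7-dimethyloct-6-enal
Product: 14 open 6R hydroxy tert-butyl ester (C6 cis to CO2tBu on C7=C11; 8S triethylsilyl ether; C13 tert-butyldimethylsilyl ether; 4R,5R-epoxide; isopropylidene terminus)
Conditions: CrCl2 (6 equiv), NiCl2 (2 mol %), DMF, rt
Reagents that add atoms: none
Why: In this Nozaki–Hiyama–Kishi coupling nickel inserts into the C7–O triflate bond and the alkenyl group passes to chromium with retention of olefin geometry and adds to the aldehyde to form C6–C7; Felkin–Anh control by the α-epoxide, whose C–O bond lies anti to the incoming group, should set C6 as R (erythro to the epoxide), and the hindered tert-butyl ester should resist the chromium alkoxide so that the open hydroxy ester is obtained.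

Step 9
Reactants: 14 open 6R hydroxy tert-butyl ester
Product: 16 6S butenolide (8S triethylsilyl ether; C13 tert-butyldimethylsilyl ether; 4R,5R-epoxide; terminal alkyne; isopropylidene terminus), via C6 mesylate 15 (not isolated)
Conditions: Ms2O, 2,6-lutidine, DMAP (cat.), ClCH2CH2Cl, 0 °C; then 60 °C
Reagents that add atoms: methanesulfonic anhydride, CS(=O)(=O)OS(C)(=O)=O (its mesyl group is carried only by 15 and is lost again before 16)
Why: The cis tert-butyl ester carbonyl should displace the C6 mesylate from the rear (5-exo-tet neighbouring-group SN2) and the resulting dioxolenium ion loses isobutene, a dealkylative lactonisation of the kind long used to make butenolides from Z-enoates with a γ-leaving group, so C6 is inverted from R to S and becomes threo to the epoxide as the target requires.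

Step 10
Reactants: 16 6S butenolide bis-silyl ether
Product: 17 C8,C13-diol
Conditions: HF·pyridine, pyridine, THF, 0 °C → rt
Reagents that add atoms: none
Why: Pyridine-buffered HF·pyridine desilylation should cleave both silyl ethers while leaving the trisubstituted epoxide, the butenolide and the alkyne intact, and it avoids bases that could deprotonate C6 next to the epoxide.

Step 11
Reactants: 17 C8,C13-diol
Product: 18 C13 acetate with free 8S hydroxyl
Conditions: AcCl (1.05 equiv), 2,4,6-collidine, CH2Cl2, −78 °C
Reagents that add atoms: acetyl chloride, CC(Cl)=O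
Why: Selective acylation with acetyl chloride and the hindered base collidine at low temperature should take the unhindered primary allylic C13 hydroxyl in preference to the secondary C8 hydroxyl beside the tetrasubstituted olefin.

Step 12
Reactants: 18 C13 acetate; 19 tigloyl chloride
Product: 20 C8 tiglate, C13 acetate (terminal alkyne; isopropylidene terminus)
Conditions: 19, pyridine, DMAP (cat.), CH2Cl2, 0 °C → rt
Reagents that add atoms: none
Why: DMAP-catalysed acylation of the remaining secondary alcohol with the acid chloride installs the tiglate, whose E olefin is the stable isomer, under bases too weak to deprotonate C6.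

Step 13
Reactants: 20 C8 tiglate, C13 acetate
Product: 22 epoxy butenolide ynal, via secondary ozonide 21 (not isolated)
Conditions: O3, CH2Cl2, −78 °C (Sudan Red 7B end point); then PPh3, −78 °C → rt
Reagents that add atoms: ozone, [O-][O+]=O
Why: In this ozonolysis the electron-rich trisubstituted isopropylidene olefin reacts far faster than the conjugated tiglate and butenolide olefins or the alkyne, the dye marks the end point, and reduction of the ozonide with PPh3 gives the C1 aldehyde.

Step 14
Reactants: 22 epoxy butenolide ynal; 23 triethylsilane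
Product: 24 C1 triethylsilyl ether of the ten-membered 2-methylene carbinol (C1 epimers)
Conditions: Ni(cod)2 (20 mol %), IPr [1,3-bis(2,6-diisopropylphenyl)imidazol-2-ylidene] (20 mol %), 23 (5 equiv), THF, slow addition of 22 (final 0.002 M), rt → 45 °C
Reagents that add atoms: none
Why: Zerovalent nickel carrying the bulky carbene binds the C1 aldehyde and the C10≡C14 alkyne and couples them oxidatively to an oxanickelacyclopentene in which C1 is bonded to the internal alkyne carbon C10; σ-bond metathesis of the Ni–O bond with Et3SiH and C–H reductive elimination then place silicon on the C1 oxygen and hydrogen on C14 and return zerovalent nickel. The closest known reaction type is the nickel/N-heterocyclic-carbene-catalysed reductive macrocyclisation of ynals with trialkylsilanes. The ten-membered carbocycle closes in the exo mode (10-exo-dig), so C14 stays outside the ring as the methylene group. The new C1 stereocentre is set by the conformation of the tethered metallacycle and needs no control, because either epimer converges on the ketone in step 16. The step needs bonding at C10 and not at C14, which the 2,6-diisopropylphenyl groups (the small alkyne hydrogen is turned towards the ligand) and the strain of the alternative eleven-membered E-cycloalkene should secure, and it needs ring closure to outrun oligomerisation, which slow addition at high dilution should secure. No free base or nucleophile is present, and the hindered tetrasubstituted butenolide olefin, the tiglate and the epoxide offer no competing partner for oxidative cyclisation.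

Step 15
Reactants: 24 C1 triethylsilyl ether
Product: 25 ten-membered 2-methylene allylic alcohol (C1 epimers)
Conditions: HF·pyridine, pyridine, THF, 0 °C
Reagents that add atoms: none
Why: Buffered fluoride desilylation of the allylic triethylsilyl ether is mild enough not to trigger transannular opening of the epoxide or loss of the esters.

Step 16
Reactants: 25 ten-membered 2-methylene allylic alcohol
Product: 26 CNP0225286.1
Conditions: Dess–Martin periodinane, NaHCO3, CH2Cl2, 0 °C
Reagents that add atoms: none
Why: Dess–Martin oxidation of the allylic alcohol under buffered neutral conditions should give the cross-conjugated α-methylene ketone and removes the undefined C1 centre.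

**Compound list**

1 | geraniol | CC(C)=CCC/C(C)=C/CO | starting material
2 | (2R,3R)-2,3-epoxygeraniol | OC[C@H]1O[C@]1(C)CCC=C(C)C | intermediate
3 | (2S,3R)-2,3-epoxy-3,7-dimethyloct-6-enal | O=C[C@H]1O[C@]1(C)CCC=C(C)C | intermediate
4 | methyl (S)-glycidate | COC(=O)[C@@H]1CO1 | starting material
5 | (trimethylsilyl)acetylene | C#C[Si](C)(C)C | starting material
6 | methyl (S)-2-hydroxy-5-(trimethylsilyl)pent-4-ynoate | COC(=O)[C@@H](O)CC#C[Si](C)(C)C | intermediate (not isolated)
7 | methyl (S)-2-hydroxypent-4-ynoate | COC(=O)[C@@H](O)CC#C | intermediate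
8 | methyl (S)-2-(triethylsilyloxy)pent-4-ynoate | COC(=O)[C@@H](O[Si](CC)(CC)CC)CC#C | intermediate
9 | tert-butyl 3-hydroxypropanoate | CC(C)(C)OC(=O)CCO | starting material
10 | tert-butyl 3-(tert-butyldimethylsilyloxy)propanoate | CC(C)(C)OC(=O)CCO[Si](C)(C)C(C)(C)C | intermediate
11 | tert-butyl (4S)-2-[(tert-butyldimethylsilyloxy)methyl]-3-oxo-4-(triethylsilyloxy)hept-6-ynoate | C#CC[C@H](O[Si](CC)(CC)CC)C(=O)C(CO[Si](C)(C)C(C)(C)C)C(=O)OC(C)(C)C | intermediate
12 | sodium enolate of 11 (enolate oxygen cis to the ester) | [Na+].C#CC[C@H](O[Si](CC)(CC)CC)/C([O-])=C(\CO[Si](C)(C)C(C)(C)C)C(=O)OC(C)(C)C | intermediate (not isolated)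
13 | tert-butyl (2Z,4S)-2-[(tert-butyldimethylsilyloxy)methyl]-4-(triethylsilyloxy)-3-(trifluoromethylsulfonyloxy)hept-2-en-6-ynoate | C#CC[C@H](O[Si](CC)(CC)CC)/C(OS(=O)(=O)C(F)(F)F)=C(\CO[Si](C)(C)C(C)(C)C)C(=O)OC(C)(C)C | intermediate
14 | open 6R hydroxy tert-butyl ester (C6 cis to the ester; 4R,5R-epoxide; 8S) | C#CC[C@H](O[Si](CC)(CC)CC)/C(=C(\CO[Si](C)(C)C(C)(C)C)C(=O)OC(C)(C)C)[C@@H](O)[C@H]1O[C@]1(C)CCC=C(C)C | intermediate
15 | C6 mesylate of 14 | C#CC[C@H](O[Si](CC)(CC)CC)/C(=C(\CO[Si](C)(C)C(C)(C)C)C(=O)OC(C)(C)C)[C@@H](OS(C)(=O)=O)[C@H]1O[C@]1(C)CCC=C(C)C | intermediate (not isolated)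
16 | 6S butenolide, C8 triethylsilyl ether, C13 tert-butyldimethylsilyl ether | C#CC[C@H](O[Si](CC)(CC)CC)C1=C(CO[Si](C)(C)C(C)(C)C)C(=O)O[C@@H]1[C@H]1O[C@]1(C)CCC=C(C)C | intermediate
17 | 6S butenolide C8,C13-diol | C#CC[C@H](O)C1=C(CO)C(=O)O[C@@H]1[C@H]1O[C@]1(C)CCC=C(C)C | intermediate
18 | 6S butenolide C13 acetate, 8S alcohol | C#CC[C@H](O)C1=C(COC(C)=O)C(=O)O[C@@H]1[C@H]1O[C@]1(C)CCC=C(C)C | intermediate
19 | tigloyl chloride, (E)-2-methylbut-2-enoyl chloride | C/C=C(\C)C(Cl)=O | starting material
20 | 6S butenolide C8 tiglate, C13 acetate | C#CC[C@H](OC(=O)/C(C)=C/C)C1=C(COC(C)=O)C(=O)O[C@@H]1[C@H]1O[C@]1(C)CCC=C(C)C | intermediate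
21 | secondary ozonide of 20 (3,3-dimethyl-1,2,4-trioxolane at C1) | C#CC[C@H](OC(=O)/C(C)=C/C)C1=C(COC(C)=O)C(=O)O[C@@H]1[C@H]1O[C@]1(C)CCC1OOC(C)(C)O1 | intermediate (not isolated)
22 | epoxy butenolide ynal | C#CC[C@H](OC(=O)/C(C)=C/C)C1=C(COC(C)=O)C(=O)O[C@@H]1[C@H]1O[C@]1(C)CCC=O | intermediate
23 | triethylsilane | CC[SiH](CC)CC | starting material
24 | C1 triethylsilyl ether of the ten-membered 2-methylene carbinol (C1 epimers) | C=C1C[C@H](OC(=O)/C(C)=C/C)C2=C(COC(C)=O)C(=O)O[C@@H]2[C@H]2O[C@]2(C)CCC1O[Si](CC)(CC)CC | intermediate
25 | ten-membered 2-methylene allylic alcohol (C1 epimers) | C=C1C[C@H](OC(=O)/C(C)=C/C)C2=C(COC(C)=O)C(=O)O[C@@H]2[C@H]2O[C@]2(C)CCC1O | intermediate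
26 | CNP0225286.1 (4R,5R,6S,8S) | C=C1C[C@H](OC(=O)/C(C)=C/C)C2=C(COC(C)=O)C(=O)O[C@@H]2[C@H]2O[C@]2(C)CCC1=O | target

**Step count and risks**

Total steps: 16. Longest linear sequence: 13 steps (steps 3, 4 and 6–16, from methyl (S)-glycidate).

Step 14. Ring closure may lose to intermolecular coupling or to bonding at C14, and zerovalent nickel may ionise the allylic C13 acetate. Fallback: setting out from 22, Markovnikov hydrostannation of the alkyne (Bu3SnH, Mo(CO)3(CNtBu)3, hydroquinone, THF, 55 °C) would give the 2-(tributylstannyl)alkene aldehyde F1. Iododestannylation (I2, CH2Cl2, 0 °C) would give the 2-iodoalkene aldehyde F2. An intramolecular Nozaki–Hiyama–Kishi reaction (CrCl2, NiCl2 cat., DMSO/THF, high dilution) would then form the same C1–C10 bond and the same ring, exo by construction. It gives the free alcohol and comes back to the route at 25.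

Step 9. The internal displacement at the carbinol carbon beside the epoxide may be sluggish, or the sulfonate may ionise so that stereospecificity is lost. Fallback: setting out from 14, intermolecular Mitsunobu inversion (PPh3, DIAD, 4-nitrobenzoic acid, toluene) would give the 6S 4-nitrobenzoate F3. Methanolysis (K2CO3, MeOH, 0 °C) would give the 6S hydroxy tert-butyl ester F4. Acid-catalysed lactonisation with retention on the tert-butyl ester (PPTS, toluene, 60 °C) would come back to the route at 16.

Step 8. The bulky tetrasubstituted alkenylchromium reagent may add to the α-epoxy aldehyde with poor facial selectivity. Fallback: setting out from 14 as obtained in admixture with its C6 epimer, Dess–Martin oxidation would converge both on the epoxy ketone F5. Chelation-controlled reduction with Zn(BH4)2 (Et2O, −20 °C), in which zinc bridges the ketone and epoxide oxygens, is known to give the erythro epoxy alcohol and comes back to the route at 14.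

Further compounds
F1 | step 14 | 2-(tributylstannyl)alkene aldehyde (C10 stannane of 22) | C=C([Sn](CCCC)(CCCC)CCCC)C[C@H](OC(=O)/C(C)=C/C)C1=C(COC(C)=O)C(=O)O[C@@H]1[C@H]1O[C@]1(C)CCC=O
F2 | step 14 | 2-iodoalkene aldehyde (C10 iodide) | C=C(I)C[C@H](OC(=O)/C(C)=C/C)C1=C(COC(C)=O)C(=O)O[C@@H]1[C@H]1O[C@]1(C)CCC=O
F3 | step 9 | 6S 4-nitrobenzoate of the open tert-butyl ester | C#CC[C@H](O[Si](CC)(CC)CC)/C(=C(\CO[Si](C)(C)C(C)(C)C)C(=O)OC(C)(C)C)[C@H](OC(=O)c1ccc(cc1)[N+](=O)[O-])[C@H]1O[C@]1(C)CCC=C(C)C
F4 | step 9 | open 6S hydroxy tert-butyl ester (C6 epimer of 14) | C#CC[C@H](O[Si](CC)(CC)CC)/C(=C(\CO[Si](C)(C)C(C)(C)C)C(=O)OC(C)(C)C)[C@H](O)[C@H]1O[C@]1(C)CCC=C(C)C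
F5 | step 8 | C6 epoxy ketone of the open tert-butyl ester | C#CC[C@H](O[Si](CC)(CC)CC)/C(=C(\CO[Si](C)(C)C(C)(C)C)C(=O)OC(C)(C)C)C(=O)[C@H]1O[C@]1(C)CCC=C(C)C
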